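**Retrosynthetic overview**
- Target 17 ⇒ Sonogashira coupling (C10–C11) of ethynyl-oxolane 11 with iodo-bromotriene 16.
- 11 ⇒ the only ring (the oxolane) is closed last in its fragment by C8–O bond formation: a stereoconvergent copper-catalysed propargylic etherification of hydroxy ester 10, released in the flask from lactone carbonate 9.
- 9 ⇒ lactol 6 + ethynyl Grignard; 6 ⇒ ynone 3 (asymmetric transfer hydrogenation sets C5) ⇒ acid chloride 1 + alkyne 2.
- 16 ⇒ hept-6-yn-1-ol 12 by hydrozirconation–iodination, one-pot oxidation/Wittig, then bromo-Wittig.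

Assumption: atom labels C1–C20 count along the chain from the ester carbonyl carbon; the ring carbons are C5 and C8, and the target is the trans-(5R,8S) oxolane.
Assumption: the (S,S)-ligand in step 6 is taken to give the (8S) centre by analogy only; if the sense is the reverse, the (R,R)-ligand is used with no other change.

**Step 1**
Reactants: 1 methyl 5-chloro-5-oxopentanoate; 2 3,3-diethoxyprop-1-yne
Product: 3 methyl 8,8-diethoxy-5-oxooct-6-ynoate
Conditions: PdCl2(PPh3)2 (2 mol%), CuI (4 mol%), Et3N (1.2 equiv), THF, rt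
Reagents that add atoms: none
Why: Acyl Sonogashira coupling: the acid chloride adds oxidatively to zerovalent palladium formed in situ, the copper acetylide transmetalates and reductive elimination gives the ynone, with ester and acetal inert.

**Step 2**
Reactants: 3 methyl 8,8-diethoxy-5-oxooct-6-ynoate
Product: 4 methyl (5R)-8,8-diethoxy-5-hydroxyoct-6-ynoate
Conditions: Ru[(R,R)-TsDPEN](p-cymene) (16-electron amido complex, 1 mol%), iPrOH, rt
Reagents that add atoms: none
Why: Noyori asymmetric transfer hydrogenation of an alkynyl ketone: the alkyne plays the role of the aryl group in the six-membered hydride-transfer transition state, so the (R,R)-catalyst gives the (5R)-propargylic alcohol (typically >95% ee) without touching ester, alkyne or acetal.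

**Step 3**
Reactants: 4 methyl (5R)-8,8-diethoxy-5-hydroxyoct-6-ynoate
Product: 6 methyl 4-[(2R)-5-hydroxyoxolan-2-yl]butanoate, via hydroxy acetal ester 5 (not isolated)
Conditions: H2 (1 atm), 10% Pd/C, EtOAc, rt; filter; then 1 M HCl, THF, 0 °C to rt
Reagents that add atoms: water, O
Why: Heterogeneous hydrogenation saturates the alkyne without affecting C5, and acetal hydrolysis gives the γ-hydroxy aldehyde, which closes to the five-membered lactol (anomer mixture).

**Step 4**
Reactants: 6 methyl 4-[(2R)-5-hydroxyoxolan-2-yl]butanoate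
Product: 8 (6R)-6-(3-hydroxypent-4-yn-1-yl)oxan-2-one, via dihydroxy ester 7 (not isolated)
Conditions: HC≡CMgBr (3.0 equiv), THF, −20 to 0 °C; 1 M HCl quench; then TsOH·H2O (5 mol%), CH2Cl2, rt
Reagents that add atoms: ethynylmagnesium bromide, C#C[Mg]Br
Why: Grignard addition to the open hydroxy-aldehyde form of the lactol (first equivalent deprotonates, second adds, the ester reacts only slowly), then acid-catalysed δ-lactonization ties up the C5 oxygen so the propargylic OH is the only free hydroxyl; C8 forms as a 1:1 mixture on purpose because step 6 erases it.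

**Step 5**
Reactants: 8 (6R)-6-(3-hydroxypent-4-yn-1-yl)oxan-2-one
Product: 9 tert-butyl 1-[(2R)-6-oxooxan-2-yl]pent-4-yn-3-yl carbonate
Conditions: Boc2O (1.5 equiv), DMAP (10 mol%), CH2Cl2, 0 °C to rt
Reagents that add atoms: di-tert-butyl dicarbonate, CC(C)(C)OC(=O)OC(=O)OC(C)(C)C
Why: DMAP-catalysed O-acylation turns the only free hydroxyl into a tert-butyl carbonate, a leaving group that ionizes under copper catalysis but survives brief carbonate-catalysed methanolysis.

**Step 6**
Reactants: 9 tert-butyl 1-[(2R)-6-oxooxan-2-yl]pent-4-yn-3-yl carbonate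
Product: 11 methyl 4-[(2R,5S)-5-ethynyloxolan-2-yl]butanoate, via hydroxy ester carbonate 10 (not isolated)
Conditions: K2CO3 (10 mol%), MeOH, 0 °C, 1 h; then [Cu(MeCN)4]PF6 (5 mol%), (S,S)-Ph-pybox (6 mol%), iPr2NEt (1.5 equiv), MeOH, −20 °C, Ar
Reagents that add atoms: methanol, CO
Why: Proposed new method: methoxide opens the δ-lactone to δ-hydroxy methyl ester 10; the copper–pybox complex (univalent copper; pybox = 2,6-bis[(4S)-4-phenyl-4,5-dihydro-1,3-oxazol-2-yl]pyridine) forms a copper acetylide, loss of tert-butyl carbonate (which falls apart to CO2 and tBuOH) gives a copper allenylidene in which C8 is planar so both C8 epimers converge, and the C5 hydroxyl attacks C8 in a 5-exo closure (effective molarity far above that of solvent MeOH) on the face left open by the ligand, setting (8S) and hence the trans-2,5 ring; the closest known chemistry is copper–pybox enantioselective propargylic etherification with external alcohols and the intramolecular propargylic amination, whereas ring closure by a secondary alkanol onto an alkyl-substituted propargylic carbonate with catalyst-controlled diastereoselection has not been shown.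

**Step 7**
Reactants: 12 hept-6-yn-1-ol
Product: 13 (6E)-7-iodohept-6-en-1-ol
Conditions: Cp2Zr(H)Cl (2.2 equiv), THF, 0 °C to rt; then I2 (1.1 equiv), 0 °C
Reagents that add atoms: iodine, II
Why: Hydrozirconation–iodination: the first equivalent of Cp2Zr(H)Cl is consumed by the OH, the second adds syn across the terminal alkyne with zirconium at the terminus, and iodine cleaves the C–Zr bond with retention to give the (E)-iodoalkene.

**Step 8**
Reactants: 13 (6E)-7-iodohept-6-en-1-ol
Product: 15 (2E,8E)-9-iodonona-2,8-dienal, via iodoheptenal 14 (not isolated)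
Conditions: TEMPO (10 mol%), PhI(OAc)2 (1.1 equiv), CH2Cl2, rt; then Ph3P=CHCHO (1.2 equiv), PhMe, 80 °C
Reagents that add atoms: (triphenylphosphoranylidene)acetaldehyde, O=CC=P(c1ccccc1)(c1ccccc1)c1ccccc1
Why: One-pot TEMPO/PhI(OAc)2 oxidation and Wittig olefination with the stabilized formyl ylide, which gives the (E)-enal (>20:1) and spares the vinyl iodide.

**Step 9**
Reactants: 15 (2E,8E)-9-iodonona-2,8-dienal
Product: 16 (1Z,3E,9E)-1-bromo-10-iododeca-1,3,9-triene
Conditions: Ph3P(CH2Br)Br (1.3 equiv), KOtBu (1.25 equiv), THF, −78 °C; then 15, −78 to −20 °C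
Reagents that add atoms: (bromomethyl)triphenylphosphonium bromide, BrC[P+](c1ccccc1)(c1ccccc1)c1ccccc1.[Br-]
Why: Wittig reaction with the non-stabilized ylide Ph3P=CHBr at low temperature gives the (Z)-bromoalkene kinetically (usually about 10:1 Z:E, minor isomer removed on AgNO3-impregnated silica), so the (1Z,3E)-bromodiene results and the vinyl iodide is inert.

**Step 10**
Reactants: 11 methyl 4-[(2R,5S)-5-ethynyloxolan-2-yl]butanoate; 16 (1Z,3E,9E)-1-bromo-10-iododeca-1,3,9-triene
Product: 17 methyl 4-[(2R,5S)-5-[(3E,9E,11Z)-12-bromododeca-3,9,11-trien-1-yn-1-yl]oxolan-2-yl]butanoate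
Conditions: Pd(PPh3)4 (5 mol%), CuI (10 mol%), Et3N (3 equiv), THF, 0 °C, Ar
Reagents that add atoms: none
Why: Sonogashira coupling: zerovalent palladium inserts into the C–I bond much faster than into the C–Br bond at 0 °C, so the alkyne couples only at the iodoalkene with retention of E geometry, and neither stereocentre nor the Z-bromodiene is touched.

**Compound list**
1 | methyl 5-chloro-5-oxopentanoate | COC(=O)CCCC(=O)Cl | starting material
2 | 3,3-diethoxyprop-1-yne | CCOC(OCC)C#C | starting material
3 | methyl 8,8-diethoxy-5-oxooct-6-ynoate | COC(=O)CCCC(=O)C#CC(OCC)OCC | intermediate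
4 | methyl (5R)-8,8-diethoxy-5-hydroxyoct-6-ynoate | COC(=O)CCC[C@@H](O)C#CC(OCC)OCC | intermediate
5 | methyl (5R)-8,8-diethoxy-5-hydroxyoctanoate | COC(=O)CCC[C@@H](O)CCC(OCC)OCC | intermediate
6 | methyl 4-[(2R)-5-hydroxyoxolan-2-yl]butanoate (anomer mixture) | COC(=O)CCC[C@@H]1CCC(O)O1 | intermediate
7 | methyl (5R)-5,8-dihydroxydec-9-ynoate (C8 epimer mixture) | COC(=O)CCC[C@@H](O)CCC(O)C#C | intermediate
8 | (6R)-6-(3-hydroxypent-4-yn-1-yl)oxan-2-one (carbinol epimer mixture) | O=C1CCC[C@H](CCC(O)C#C)O1 | intermediate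
9 | tert-butyl 1-[(2R)-6-oxooxan-2-yl]pent-4-yn-3-yl carbonate (epimer mixture) | O=C1CCC[C@H](CCC(OC(=O)OC(C)(C)C)C#C)O1 | intermediate
10 | methyl (5R)-8-[(tert-butoxycarbonyl)oxy]-5-hydroxydec-9-ynoate (C8 epimer mixture) | COC(=O)CCC[C@@H](O)CCC(OC(=O)OC(C)(C)C)C#C | intermediate
11 | methyl 4-[(2R,5S)-5-ethynyloxolan-2-yl]butanoate | COC(=O)CCC[C@@H]1CC[C@@H](C#C)O1 | intermediate
12 | hept-6-yn-1-ol | OCCCCCC#C | starting material
13 | (6E)-7-iodohept-6-en-1-ol | OCCCCC/C=C/I | intermediate
14 | (6E)-7-iodohept-6-enal | O=CCCCC/C=C/I | intermediate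
15 | (2E,8E)-9-iodonona-2,8-dienal | O=C/C=C/CCCC/C=C/I | intermediate
16 | (1Z,3E,9E)-1-bromo-10-iododeca-1,3,9-triene | Br/C=C\C=C\CCCC/C=C/I | intermediate
17 | methyl 4-[(2R,5S)-5-[(3E,9E,11Z)-12-bromododeca-3,9,11-trien-1-yn-1-yl]oxolan-2-yl]butanoate | COC(=O)CCC[C@@H]1CC[C@@H](C#C/C=C/CCCC/C=C/C=C\Br)O1 | target

**Totals**
Total step count: 10. Longest linear sequence: 7 (steps 1–6, then step 10).

**Three steps most likely to fail**

Step 6 (the new copper-catalysed ring closure). Risks are capture of the allenylidene by MeOH, loss of a C7 proton to give a conjugated enyne, and weak or reversed facial control. The fallback uses known chemistry only, sets out from lactol 6 and returns at 11. Lactol 6 is methylenated with Ph3P=CH2 (from Ph3PCH3Br and KOtBu, THF, 0 °C, quenched cold) to methyl (5R)-5-hydroxynon-8-enoate F3. Mukaiyama aerobic oxidative cyclization with Co(modp)2 (modp = 1-morpholinocarbamoyl-4,4-dimethylpentane-1,3-dionate; divalent cobalt), O2 and tBuOOH in iPrOH at 55 °C then forms the C8–O bond and gives the trans ring, methyl 4-[(2R,5S)-5-(hydroxymethyl)oxolan-2-yl]butanoate F4 (trans selectivity is normally >20:1 for such pentenols). Parikh–Doering oxidation (SO3·pyridine, DMSO, iPr2NEt) gives methyl 4-[(2R,5S)-5-formyloxolan-2-yl]butanoate F5, and Ohira–Bestmann homologation (dimethyl (1-diazo-2-oxopropyl)phosphonate, K2CO3, MeOH) gives 11.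

Step 10 (iodide-versus-bromide selectivity in the Sonogashira coupling). If the bromodiene also couples, the order of the last two bond formations is reversed. This fallback sets out from 11 and 15 and returns at 17. Alkyne 11 is coupled with iodo-enal 15, which carries no C–Br bond (Pd(PPh3)4, CuI, Et3N, THF, 0 °C), to give methyl 4-[(2R,5S)-5-[(3E,9E)-11-oxoundeca-3,9-dien-1-yn-1-yl]oxolan-2-yl]butanoate F6. The Z-bromoalkene is then installed last with Ph3P=CHBr (from Ph3P(CH2Br)Br and KOtBu, THF, −78 °C), giving 17.

Step 4 (ethynyl Grignard on a lactol that also carries a methyl ester). If ester attack or incomplete lactonization spoils the step, the C5 oxygen is locked in the lactone before the aldehyde is released. This fallback sets out from 4 and returns at 8. Compound 4 is hydrogenated as in step 3 but 5 is isolated and lactonized with DBU (20 mol%) in toluene at 80 °C to (6R)-6-(3,3-diethoxypropyl)oxan-2-one F1. The acetal is cleaved with Amberlyst-15 in wet acetone to 3-[(2R)-6-oxooxan-2-yl]propanal F2, and HC≡CMgBr (1.1 equiv, THF, −78 to −40 °C) adds to the aldehyde only, giving 8.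

**Further compounds**
F1 | step 4 | (6R)-6-(3,3-diethoxypropyl)oxan-2-one | O=C1CCC[C@H](CCC(OCC)OCC)O1
F2 | step 4 | 3-[(2R)-6-oxooxan-2-yl]propanal | O=C1CCC[C@H](CCC=O)O1
F3 | step 6 | methyl (5R)-5-hydroxynon-8-enoate | COC(=O)CCC[C@@H](O)CCC=C
F4 | step 6 | methyl 4-[(2R,5S)-5-(hydroxymethyl)oxolan-2-yl]butanoate | COC(=O)CCC[C@@H]1CC[C@@H](CO)O1
F5 | step 6 | methyl 4-[(2R,5S)-5-formyloxolan-2-yl]butanoate | COC(=O)CCC[C@@H]1CC[C@@H](C=O)O1
F6 | step 10 | methyl 4-[(2R,5S)-5-[(3E,9E)-11-oxoundeca-3,9-dien-1-yn-1-yl]oxolan-2-yl]butanoate | COC(=O)CCC[C@@H]1CC[C@@H](C#C/C=C/CCCC/C=C/C=O)O1
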